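**Plan**

1. Numbering: ring C1 (carbinol carbon carrying the CH2OBz carbon C7), C2 (OH), C3 (OBz), C4 (OH), C5=C6. Cuts, from the target backwards: the O1/O2 acetonide; C4–H (carbinol from a C4 ketone); C5=C6 (ring-closing metathesis); C4–C5 (vinyl addition to a C4 aldehyde); the two benzoates; C6=CH2 (Wittig on a lactol); C1–C7 (crossed aldol with formaldehyde) on diacetone-D-mannose.
2. Enabling feature: C1 lies between C6, which can stand at the aldehyde level, and C2, whose OH is cis to the C1 OH. In the mannofuranose, O1 and O2 are tied in a cis-fused dioxolane and O3 holds the C6 aldehyde as a furanose lactol, so C1 is an enolisable α-carbon inside a bicyclic frame that accepts only one configuration.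
3. Forward order: C1–C7 bond on the intact furanose; Wittig opening of the lactol (C6 vinyl), which frees O3 beside the new O7 so that both benzoates go on together; terminal acetonide cut to the C4 aldehyde; vinyl addition (C5); cyclohexene ring by metathesis; C4 oxidised to the enone and reduced; acetonide removed.
4. Stereochemistry: C2 and C3 are C3 and C4 of D-mannose. C1 is set in the aldol by the dioxolane/lactol ring fusion (stereoconvergent; the original C–H centre is erased). C4 is set by axial hydride delivery to the cyclic enone, which also funnels both epimers from the vinyl addition.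

Key step: step 1

Remark: compounds 9 and 10 are carried as mixtures of epimers at the carbinol carbon that is oxidised in step 7 (their SMILES leave this centre open), and lactol 4 is an anomeric mixture (one anomer drawn).

**Route**

Step 1
Reactants: 1 2,3:5,6-di-O-isopropylidene-α-D-mannofuranose (diacetone-D-mannose); 2 formaldehyde (37% aqueous solution)
Product: 4 2-C-(hydroxymethyl)-2,3:5,6-di-O-isopropylidene-D-mannofuranose, via acyclic aldol aldehyde 3 (not isolated)
Conditions: aq. HCHO (excess), K2CO3, MeOH, 65 °C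
Reagents that add atoms: none
Why: Carbonate opens the lactol to the sugar C-1 aldehyde and reversibly removes H-2, giving an enolate exocyclic to the 2,3-dioxolane whose carbon (the future ring C1) adds to formaldehyde; the adduct has no α-hydrogen and cannot enolise further (crossed aldol addition, closest known type: hydroxymethylation of 2,3-O-isopropylidene furanose lactols with formaldehyde and carbonate, as used for hamamelose-type branched sugars). The one ring closed in the step, the furanose hemiacetal, re-forms by 5-exo-trig addition of O-4 to the aldehyde. The new fully substituted stereocentre is controlled by the dioxolane and the lactol: formaldehyde enters anti to the C-4 side chain on the neighbouring ring carbon, and only the adduct with the formyl group cis to C-4 can close to the cis-fused bicyclic lactol, whereas the other adduct stays a free β-hydroxy aldehyde that reverts by retro-aldol, so either enolate face and either anomer should end in the one configuration with O-2 cis to O-3 and CH2OH trans to C-4. The step needs C-alkylation at C-2 without β-elimination of O-3, without a second hydroxymethylation and without Cannizzaro reduction; the C3–O3 bond is held in the plane of the dioxolane, orthogonal to the enolate π system, the product has no further enolisable position, and potassium carbonate is too weak a base to drive hydride transfer.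

Step 2
Reactants: 4 2-C-(hydroxymethyl)-2,3:5,6-di-O-isopropylidene-D-mannofuranose
Product: 5 1,2-dideoxy-3-C-(hydroxymethyl)-3,4:6,7-di-O-isopropylidene-D-manno-hept-1-enitol
Conditions: Ph3PCH3Br, n-BuLi (excess ylide), THF, −78 °C → rt
Reagents that add atoms: methyltriphenylphosphonium bromide (as its ylide), C[P+](c1ccccc1)(c1ccccc1)c1ccccc1.[Br-]
Why: Wittig methylenation of the ring-opened aldehyde form of the lactol should turn the sugar C-1 into the vinyl CH that becomes ring C6 and at the same time free the furanose oxygen as the hydroxyl on the future C3, with no stereocentre touched and the excess lithium ylide holding both hydroxyls as lithium alkoxides that are slow to undergo retro-aldol loss of formaldehyde.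

Step 3
Reactants: 5 1,2-dideoxy-3-C-(hydroxymethyl)-3,4:6,7-di-O-isopropylidene-D-manno-hept-1-enitol
Product: 6 5-O-benzoyl-3-C-[(benzoyloxy)methyl]-1,2-dideoxy-3,4:6,7-di-O-isopropylidene-D-manno-hept-1-enitol
Conditions: BzCl, pyridine, DMAP (cat.), CH2Cl2, 0 °C → rt
Reagents that add atoms: benzoyl chloride, O=C(Cl)c1ccccc1
Why: Acylation with benzoyl chloride under nucleophilic (DMAP) catalysis should esterify the only two free hydroxyls, the primary one on C7 and the secondary one on the future C3, which are exactly the benzoylated positions of the target, so the esters go on without a protecting-group step and no stereocentre is affected.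

Step 4
Reactants: 6 5-O-benzoyl-3-C-[(benzoyloxy)methyl]-1,2-dideoxy-3,4:6,7-di-O-isopropylidene-D-manno-hept-1-enitol
Product: 8 (2S,3S,4S)-2-(benzoyloxy)-4-[(benzoyloxy)methyl]-3,4-(isopropylidenedioxy)hex-5-enal, via terminal glycol 7 (not isolated)
Conditions: H5IO6, EtOAc, rt; crude aldehyde used at once
Reagents that add atoms: none
Why: Periodic acid in ethyl acetate should hydrolyse the terminal, less hindered dioxolane selectively and cleave the resulting glycol in the same flask (acetal hydrolysis followed by Malaprade glycol cleavage, a one-pot sequence established for terminal acetonides of di-O-isopropylidene sugars), while the internal dioxolane at the fully substituted carbon and both esters stay in place, the benzoate on the neighbouring oxygen rules out over-cleavage, and the non-basic medium preserves the α-benzoyloxy stereocentre (future C3).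

Step 5
Reactants: 8 (2S,3S,4S)-2-(benzoyloxy)-4-[(benzoyloxy)methyl]-3,4-(isopropylidenedioxy)hex-5-enal
Product: 9 (3RS,4R,5S,6S)-4-(benzoyloxy)-6-[(benzoyloxy)methyl]-5,6-(isopropylidenedioxy)octa-1,7-dien-3-ol
Conditions: CH2=CHBr, CrCl2, NiCl2 (cat.), DMF, rt
Reagents that add atoms: vinyl bromide, C=CBr
Why: Nozaki–Hiyama–Kishi vinylation should add the vinyl group (future C5) to the aldehyde alone, because the vinylchromium(III) reagent is non-basic and unreactive towards esters, so the α-benzoyloxy centre is not epimerised and the benzoates are not attacked; the new carbinol centre (future C4) is left uncontrolled on purpose, since both epimers converge on one ketone in step 7.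

Step 6
Reactants: 9 (3RS,4R,5S,6S)-4-(benzoyloxy)-6-[(benzoyloxy)methyl]-5,6-(isopropylidenedioxy)octa-1,7-dien-3-ol
Product: 10 [(1S,2S,3R,4RS)-3-(benzoyloxy)-4-hydroxy-1,2-(isopropylidenedioxy)cyclohex-5-en-1-yl]methyl benzoate
Conditions: Grubbs II catalyst (5 mol%), CH2Cl2, 40 °C
Reagents that add atoms: none
Why: Ring-closing olefin metathesis should form the C5=C6 bond and the cyclohexene ring with loss of ethylene, the cis-dioxolane holding the two vinyl-bearing arms on the same face and the catalyst loading on the unhindered allylic-alcohol vinyl group before closing onto the vinyl group at the fully substituted carbon; no stereocentre changes.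

Step 7
Reactants: 10 [(1S,2S,3R,4RS)-3-(benzoyloxy)-4-hydroxy-1,2-(isopropylidenedioxy)cyclohex-5-en-1-yl]methyl benzoate
Product: 11 [(1S,2S,3S)-3-(benzoyloxy)-1,2-(isopropylidenedioxy)-4-oxocyclohex-5-en-1-yl]methyl benzoate
Conditions: Dess–Martin periodinane, NaHCO3, CH2Cl2, 0 °C → rt
Reagents that add atoms: none
Why: Dess–Martin oxidation of the secondary allylic alcohol under bicarbonate buffer should turn both C4 epimers into the single enone without base-induced epimerisation at C3 or β-elimination of the dioxolane oxygen.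

Step 8
Reactants: 11 [(1S,2S,3S)-3-(benzoyloxy)-1,2-(isopropylidenedioxy)-4-oxocyclohex-5-en-1-yl]methyl benzoate
Product: 12 [(1S,2S,3R,4S)-3-(benzoyloxy)-4-hydroxy-1,2-(isopropylidenedioxy)cyclohex-5-en-1-yl]methyl benzoate
Conditions: NaBH4, CeCl3·7H2O, MeOH, −78 °C; AcOH quench at −78 °C
Reagents that add atoms: none
Why: Luche 1,2-reduction should deliver hydride axially to the α face of the enone, anti to the axial C3–H of the half-chair in which the C3 benzoate, O2 and the CH2OBz group are pseudo-equatorial and the dioxolane shields the β face, which sets C4 as the β (4S) alcohol trans to the C3 benzoate, in line with the behaviour of 6-oxygenated cyclohex-2-enones of the conduritol series; the low temperature and acidic quench are meant to stop benzoyl migration from O3 to the new O4.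

Step 9
Reactants: 12 [(1S,2S,3R,4S)-3-(benzoyloxy)-4-hydroxy-1,2-(isopropylidenedioxy)cyclohex-5-en-1-yl]methyl benzoate
Product: 13 [(1S,2S,3R,4S)-3-(benzoyloxy)-1,2,4-trihydroxycyclohex-5-en-1-yl]methyl benzoate (target)
Conditions: TFA–H2O (4:1), CH2Cl2, 0 °C → rt
Reagents that add atoms: none
Why: Acid-catalysed hydrolysis of the isopropylidene acetal should release the cis C1/C2 diol and give the target, acidic conditions being chosen because they do not promote benzoyl migration among the neighbouring hydroxyls and touch no stereocentre.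

**Compound list**

1 | 2,3:5,6-di-O-isopropylidene-α-D-mannofuranose (diacetone-D-mannose) | O[C@@H]1[C@@H](OC2(C)C)[C@@H](O2)[C@H](O1)[C@H]3COC(C)(C)O3 | starting material
2 | formaldehyde | C=O | starting material
3 | 2-C-(hydroxymethyl)-2,3:5,6-di-O-isopropylidene-aldehydo-D-mannose (acyclic aldol aldehyde) | O=C[C@@](CO)(OC1(C)C)[C@@H](O1)[C@H](O)[C@H]2COC(C)(C)O2 | intermediate (not isolated)
4 | 2-C-(hydroxymethyl)-2,3:5,6-di-O-isopropylidene-D-mannofuranose | O[C@@H]1[C@@](CO)(OC2(C)C)[C@@H](O2)[C@H](O1)[C@H]3COC(C)(C)O3 | intermediate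
5 | 1,2-dideoxy-3-C-(hydroxymethyl)-3,4:6,7-di-O-isopropylidene-D-manno-hept-1-enitol | C=C[C@@](CO)(OC1(C)C)[C@@H](O1)[C@H](O)[C@H]2COC(C)(C)O2 | intermediate
6 | 5-O-benzoyl-3-C-[(benzoyloxy)methyl]-1,2-dideoxy-3,4:6,7-di-O-isopropylidene-D-manno-hept-1-enitol | C=C[C@@](COC(=O)c1ccccc1)(OC2(C)C)[C@@H](O2)[C@H](OC(=O)c3ccccc3)[C@H]4COC(C)(C)O4 | intermediate
7 | 5-O-benzoyl-3-C-[(benzoyloxy)methyl]-1,2-dideoxy-3,4-O-isopropylidene-D-manno-hept-1-enitol (terminal glycol) | C=C[C@@](COC(=O)c1ccccc1)(OC2(C)C)[C@@H](O2)[C@H](OC(=O)c3ccccc3)[C@H](O)CO | intermediate (not isolated)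
8 | (2S,3S,4S)-2-(benzoyloxy)-4-[(benzoyloxy)methyl]-3,4-(isopropylidenedioxy)hex-5-enal | C=C[C@@](COC(=O)c1ccccc1)(OC2(C)C)[C@@H](O2)[C@H](OC(=O)c3ccccc3)C=O | intermediate
9 | (3RS,4R,5S,6S)-4-(benzoyloxy)-6-[(benzoyloxy)methyl]-5,6-(isopropylidenedioxy)octa-1,7-dien-3-ol (both C3 epimers) | C=C[C@@](COC(=O)c1ccccc1)(OC2(C)C)[C@@H](O2)[C@H](OC(=O)c3ccccc3)C(O)C=C | intermediate
10 | [(1S,2S,3R,4RS)-3-(benzoyloxy)-4-hydroxy-1,2-(isopropylidenedioxy)cyclohex-5-en-1-yl]methyl benzoate (both C4 epimers) | O=C(OC[C@@]1(OC(C)(C)O2)C=CC(O)[C@@H](OC(=O)c3ccccc3)[C@@H]12)c1ccccc1 | intermediate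
11 | [(1S,2S,3S)-3-(benzoyloxy)-1,2-(isopropylidenedioxy)-4-oxocyclohex-5-en-1-yl]methyl benzoate | O=C(OC[C@@]1(OC(C)(C)O2)C=CC(=O)[C@@H](OC(=O)c3ccccc3)[C@@H]12)c1ccccc1 | intermediate
12 | [(1S,2S,3R,4S)-3-(benzoyloxy)-4-hydroxy-1,2-(isopropylidenedioxy)cyclohex-5-en-1-yl]methyl benzoate | O=C(OC[C@@]1(OC(C)(C)O2)C=C[C@H](O)[C@@H](OC(=O)c3ccccc3)[C@@H]12)c1ccccc1 | intermediate
13 | [(1S,2S,3R,4S)-3-(benzoyloxy)-1,2,4-trihydroxycyclohex-5-en-1-yl]methyl benzoate | O=C(OC[C@@]1(O)C=C[C@H](O)[C@@H](OC(=O)c2ccccc2)[C@@H]1O)c1ccccc1 | target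

**Step count and risks**

Total steps: 9. Longest linear sequence: 9 steps (1 → 13).

Steps most likely to fail:

1. Step 2 (Wittig on the hydroxymethyl lactol). What may go wrong: retro-aldol loss of formaldehyde from the C7 alkoxide of the ring-opened aldehyde (the ylide would trap the formaldehyde and the unbranched alkene would result), together with slow olefination of the neopentyl-type aldehyde. Fallback: it sets out from 4 and comes back at 5. The primary hydroxyl is silylated first (TBDPSCl, imidazole, DMF, 0 °C) to the silyl ether 2-C-[(tert-butyldiphenylsilyloxy)methyl]-2,3:5,6-di-O-isopropylidene-D-mannofuranose F1, in which no aldolate can form. Wittig methylenation as in step 2 should then give the silylated heptenitol 3-C-[(tert-butyldiphenylsilyloxy)methyl]-1,2-dideoxy-3,4:6,7-di-O-isopropylidene-D-manno-hept-1-enitol F2, and TBAF in THF should remove the silyl group to return diol 5.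

2. Step 5 (vinylation of the α-benzoyloxy aldehyde). What may go wrong: enolisation of the aldehyde during its formation and vinylation (loss of the C3 configuration or β-elimination of the dioxolane oxygen) and transfer of a benzoyl group to the new metal alkoxide. Fallback: it sets out from 5 and comes back at 11, keeping O3 and O7 as ethers until the ring and the ketone exist. NaH/PMBCl in DMF should give the bis-ether 1,2-dideoxy-3,4:6,7-di-O-isopropylidene-5-O-(4-methoxybenzyl)-3-C-[(4-methoxybenzyloxy)methyl]-D-manno-hept-1-enitol F3. H5IO6 in EtOAc should cut the terminal acetonide through the glycol 1,2-dideoxy-3,4-O-isopropylidene-5-O-(4-methoxybenzyl)-3-C-[(4-methoxybenzyloxy)methyl]-D-manno-hept-1-enitol F4 to the aldehyde (2S,3S,4S)-3,4-(isopropylidenedioxy)-2-(4-methoxybenzyloxy)-4-[(4-methoxybenzyloxy)methyl]hex-5-enal F5. Vinylmagnesium bromide (THF, −78 °C) should give the dienol (3RS,4R,5S,6S)-5,6-(isopropylidenedioxy)-4-(4-methoxybenzyloxy)-6-[(4-methoxybenzyloxy)methyl]octa-1,7-dien-3-ol F6. Grubbs II should close the ring to the cyclohexenol (1RS,4S,5S,6R)-4,5-(isopropylidenedioxy)-6-(4-methoxybenzyloxy)-4-[(4-methoxybenzyloxy)methyl]cyclohex-2-en-1-ol F7, and Dess–Martin oxidation should give the enone (4S,5S,6S)-4,5-(isopropylidenedioxy)-6-(4-methoxybenzyloxy)-4-[(4-methoxybenzyloxy)methyl]cyclohex-2-en-1-one F8. DDQ (CH2Cl2/pH 7 buffer) should remove both PMB groups to the diol enone (4S,5S,6S)-6-hydroxy-4-(hydroxymethyl)-4,5-(isopropylidenedioxy)cyclohex-2-en-1-one F9, and BzCl/pyridine should esterify both hydroxyls to return enone 11.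

3. Step 8 (Luche reduction). What may go wrong: hydride delivery to the β face (poor facial selectivity, giving the C4 epimer) or benzoyl migration from O3 to the new alkoxide. Fallback: it sets out from 10 and comes back at 12 without passing the ketone. The 4R epimer of 10 (the epimer expected to predominate from a Felkin–Anh vinyl addition, separated by chromatography) is inverted by a Mitsunobu reaction with chloroacetic acid (PPh3, DIAD, toluene) to the chloroacetate [(1S,2S,3R,4S)-3-(benzoyloxy)-4-(chloroacetoxy)-1,2-(isopropylidenedioxy)cyclohex-5-en-1-yl]methyl benzoate F10; this is a direct SN2 displacement, since the cis C3 benzoate cannot participate. Thiourea/NaHCO3 in EtOH should then cleave the chloroacetate selectively to return 12.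

**Further compounds**

F1 | step 2 | 2-C-[(tert-butyldiphenylsilyloxy)methyl]-2,3:5,6-di-O-isopropylidene-D-mannofuranose | O[C@@H]1[C@@](CO[Si](c2ccccc2)(c2ccccc2)C(C)(C)C)(OC3(C)C)[C@@H](O3)[C@H](O1)[C@H]4COC(C)(C)O4
F2 | step 2 | 3-C-[(tert-butyldiphenylsilyloxy)methyl]-1,2-dideoxy-3,4:6,7-di-O-isopropylidene-D-manno-hept-1-enitol | C=C[C@@](CO[Si](c1ccccc1)(c1ccccc1)C(C)(C)C)(OC2(C)C)[C@@H](O2)[C@H](O)[C@H]3COC(C)(C)O3
F3 | step 5 | 1,2-dideoxy-3,4:6,7-di-O-isopropylidene-5-O-(4-methoxybenzyl)-3-C-[(4-methoxybenzyloxy)methyl]-D-manno-hept-1-enitol | C=C[C@@](COCc1ccc(OC)cc1)(OC2(C)C)[C@@H](O2)[C@H](OCc3ccc(OC)cc3)[C@H]4COC(C)(C)O4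
F4 | step 5 | 1,2-dideoxy-3,4-O-isopropylidene-5-O-(4-methoxybenzyl)-3-C-[(4-methoxybenzyloxy)methyl]-D-manno-hept-1-enitol | C=C[C@@](COCc1ccc(OC)cc1)(OC2(C)C)[C@@H](O2)[C@H](OCc3ccc(OC)cc3)[C@H](O)CO
F5 | step 5 | (2S,3S,4S)-3,4-(isopropylidenedioxy)-2-(4-methoxybenzyloxy)-4-[(4-methoxybenzyloxy)methyl]hex-5-enal | C=C[C@@](COCc1ccc(OC)cc1)(OC2(C)C)[C@@H](O2)[C@H](OCc3ccc(OC)cc3)C=O
F6 | step 5 | (3RS,4R,5S,6S)-5,6-(isopropylidenedioxy)-4-(4-methoxybenzyloxy)-6-[(4-methoxybenzyloxy)methyl]octa-1,7-dien-3-ol | C=C[C@@](COCc1ccc(OC)cc1)(OC2(C)C)[C@@H](O2)[C@H](OCc3ccc(OC)cc3)C(O)C=C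
F7 | step 5 | (1RS,4S,5S,6R)-4,5-(isopropylidenedioxy)-6-(4-methoxybenzyloxy)-4-[(4-methoxybenzyloxy)methyl]cyclohex-2-en-1-ol | COc1ccc(COC[C@@]2(OC(C)(C)O3)C=CC(O)[C@@H](OCc4ccc(OC)cc4)[C@@H]23)cc1
F8 | step 5 | (4S,5S,6S)-4,5-(isopropylidenedioxy)-6-(4-methoxybenzyloxy)-4-[(4-methoxybenzyloxy)methyl]cyclohex-2-en-1-one | COc1ccc(COC[C@@]2(OC(C)(C)O3)C=CC(=O)[C@@H](OCc4ccc(OC)cc4)[C@@H]23)cc1
F9 | step 5 | (4S,5S,6S)-6-hydroxy-4-(hydroxymethyl)-4,5-(isopropylidenedioxy)cyclohex-2-en-1-one | OC[C@@]1(OC(C)(C)O2)C=CC(=O)[C@@H](O)[C@@H]12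
F10 | step 8 | [(1S,2S,3R,4S)-3-(benzoyloxy)-4-(chloroacetoxy)-1,2-(isopropylidenedioxy)cyclohex-5-en-1-yl]methyl benzoate | O=C(OC[C@@]1(OC(C)(C)O2)C=C[C@H](OC(=O)CCl)[C@@H](OC(=O)c3ccccc3)[C@@H]12)c1ccccc1
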